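The constants are those of an exercise.

An easy step comes first: two E make E2, which then leaks slowly to J, the intermediate of a consecutive pair.

    E2 ⇌ J (K1 = 0.99, k1 = 0.0397 s⁻¹)
    2 E → E2 (k2 = 629 L mol⁻¹ s⁻¹)

common to all: time 3.0 s

| run | E |
|---|---|
| cedar | 2.5 × 10⁻⁴ M |
| elm | 5.0 × 10⁻⁴ M |
| birch | 0.0010 M |

* share of E2 in all that became E2 or J for cedar, elm, birch, in this order
* the shape of the row from first to last (falls, then rises / falls all the way / hardly changes / rises all the way / rises, then falls)

- percent here means E units held: one E2 or J counts as two
- a doubled species enters its step squared and goes two at a time
- "hardly changes" means that all values lie within two and a half points (for a concentration: within two and a half percent of the largest)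
- run time (cedar): 3.0 s

Take a as the charge times twice the making constant: 0.315 s⁻¹ in cedar, 0.629 s⁻¹ in elm and 1.26 s⁻¹ in birch. The fraction of the charge that has left E by time t is then at over one plus at.

Now you need the mean age, the time a formed unit has on average stood since it was made: t minus ln(one plus at)/a, divided by that fraction. Cedar gives 1.83 s, elm 2.01 s and birch 2.22 s.

Cedar's mean age is shorter than 17 s, the half-life of E2 by its forward loss to J, so a first leak is the loss constant times the age: 7.25% in cedar.

That treats every formed unit as E2 throughout, so put the answer back. As an estimate, multiply the leak by one minus half of itself times 2.01, a factor that counts both the forward loss of E2 and J running back. The leak becomes 6.73% in cedar, 7.34% in elm and 8.04% in birch. Your row of E2 shares is therefore 93.3%, 92.7%, 92.0%, a spread of 1.3 percentage points, inside the band that counts as hardly changing.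

The forecast gave 93.35%, 92.71% and 91.99%, “so the row hardly changes”. The flasks give 93.3%, 92.7% and 92.0%: hardly changes.

In cedar at 3.00 s, E2 is still made 4.99 times faster than it is used up, each step taken net, and its half-life by forward loss to J, 17 s, is longer than the mean age of 1.83 s, with J at 3.23% beside E2 at 45.3%. In birch the mean age of 2.22 s gives a leak of 8.04% on the 79.1% that has left E, which is 6.36% of the charge as J, and birch stood at 6.33% J at 3.00 s.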